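At early times I count entries rather than hours: each substrate that free catalyst takes up makes one catalyst intermediate A, which then goes on with partner at 4.8 h⁻¹ or is caught by capture agent at 0.24 h⁻¹, both as charged.

substrate 0.50 M; partner 0.750 M; capture agent 0.0500 M; free catalyst 18 mM

    catalyst intermediate B ⇌ catalyst intermediate C (K1 = 2.1, k1 = 6.1 h⁻¹)
    catalyst intermediate A + capture agent → trapped intermediate (k2 = 4.8 L mol⁻¹ h⁻¹)
    partner + catalyst intermediate A → catalyst intermediate B (k3 = 6.4 L mol⁻¹ h⁻¹)
    catalyst intermediate C → free catalyst + target (k4 = 0.88 h⁻¹)
    partner → decomposed reagent (k5 = 0.034 h⁻¹)
    substrate + free catalyst → catalyst intermediate A (k6 = 180 L mol⁻¹ h⁻¹)

- the form that holds most of the catalyst when 30 % of the substrate are converted (catalyst intermediate B / catalyst intermediate C / trapped intermediate / catalyst intermediate A / free catalyst)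
- its share of the catalyst then
- apparent order in partner when 30 % of the substrate are converted (percent change of the rate of making target for one percent more partner charged)
- factor on the rate of making target when 30 % of the substrate are converted if free catalyst is charged twice over

I call the leak, λ, the chance that a newly made catalyst intermediate A is caught by capture agent rather than taken on by partner. At the charge it is:

λ = 0.24 h⁻¹ / (0.24 h⁻¹ + 4.8 h⁻¹) = 0.0476

Conversion counts the entries per catalyst charged, n, however long they took:

n = 0.50 M × 30 % / 18 mM = 8.33

The trapped share of the catalyst is then about nλ, or 39.7 %.

My objection is that λ does not stay put, because partner decays over the 23.1 h before the look. Decay by itself leaves this much partner: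

partner ≈ 0.341 M, so late λ ≈ 0.0989

This neglects partner drawn off by the rounds and capture agent used up, which pull in opposite directions, so I let them stand against each other. A plain average of the two leaks would give late entries the same weight as early ones, but I expect entries to come early rather than late, so as a judgement I take the geometric mean, which is lower:

mean λ = 0.0686, trapped share s = n × mean λ = 57.2 %

That leaves 42.8 % for the forms in the round, so I name trapped intermediate as the largest holder.

The same count serves the other two questions. At fixed conversion n stays fixed, and λ falls about as partner rises, so one percent more partner takes one percent off s. The working share then gains, which gives an order of s/(1 − s) = 1.34. This counts partner through the leak and ignores what partner does inside the round, so I hold it as a partial figure. Twice the catalyst halves n, which gives a factor of 2(1 − s/2)/(1 − s) = 3.34.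

The forecast names trapped intermediate at 56 %, with order 2.8 and factor 4.1, holding that “history makes the rate at fixed conversion far more sensitive”. Its order and factor both stand above mine.

This flask reaches the look at 23.1 h, where trapped intermediate holds 55.2 %. The order in partner is 1.8 and the factor is 3.85. The forecast's share and factor hold, but its order stands too high, and my order and factor fall short.

Read back from this flask, the mean leak is 0.0663, lying between my two ends. In the second flask, the same run without the capture step, λ is zero and the working share should rise from 44.8 % to the whole; if the forms in the round kept their proportions, that is a rate 2.23 times the actual one, and that run gives 2.30. The largest single effect on the order is this capture step: without it, the order in partner falls from 1.8 to 0.29.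

Its constants stand for no real mixture, and the outcome is calculated.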